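The flask holds 0.50 M of starting material and 1.0 mM of free catalyst, and we want the top of its target curve.

| setting | winter | spring | autumn | flask |
|---|---|---|---|---|
| starting material | 0.25 M | 1 M | 0.50 M | 0.50 M |
| free catalyst | 1 mM | 1 mM | 0.50 mM | 1.0 mM |
| remark | run made earlier | run made earlier | run made earlier |  |
| time |  |  |  | 8.0 h |

| run | time / h | target / % | starting material / % |
|---|---|---|---|
| winter | 0.167 | 43.0 | 53.4 |
| winter | 0.500 | 72.8 | 10.5 |
| winter | 2.00 | 30.3 | 0 |
| winter | 6.00 | 3.4 | 0 |
| spring | 0.167 | 21.6 | 75.3 |
| spring | 0.500 | 52.0 | 35.5 |
| spring | 2.00 | 35.8 | 0 |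
| spring | 6.00 | 2.8 | 0 |
| autumn | 0.167 | 17.4 | 81.8 |
| autumn | 0.500 | 41.7 | 49.7 |
| autumn | 2.00 | 40.6 | 0 |
| autumn | 6.00 | 2.5 | 0 |

(standard deviation of a reading: 1 percentage point)

- what was read earlier has a scatter of 1 percentage point, one standard deviation

- when, up to 8.0 h, the flask holds most target
- the amount of target, in percent of the starting material charged, at that time

Winter, spring and autumn read 0%, 0% and 0% starting material at 2.00 h, so we read the fall of target from there as its loss. Summing target over these runs at 2.00 h and 6.00 h gives a first-order loss of 0.627 h⁻¹.

For the consumption of starting material we use the integrated saturation law: K times ln(charge/[starting material]), plus the drop in [starting material], equals V times time. Winter and spring at 0.500 h give K = 0.346 M and V = 2.01 M h⁻¹. Autumn, with half the free catalyst, gives 0.987 M h⁻¹, half that V.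

Averaging the law over the charge gives 0.297 h for the flask, our mean birth time: the average moment at which target is made, equal to K plus half the charge, divided by V.

Our curve for the flask starts at 1.19 M h⁻¹. It tops where making falls to the loss. Taking winter's 72.8% as the level, that leaves 0.0444 M of starting material, at 0.645 h. Averaging over what has reacted by then puts birth at 0.245 h, so our top is 71.0%. Afterwards the curve follows the charge decaying from the birth time, reaching 9.82% at 4.00 h.

The forecast, holding that “target is lost roughly first-order”, gave 0.65 h (0.55 h to 0.78 h) and 70% (66% to 73%); our top is slightly higher.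

The flask gives 69.7% at 0.658 h.

    starting material + free catalyst → catalyst intermediate A (k = 92.0 M⁻¹ min⁻¹)
    catalyst intermediate A ⇌ catalyst intermediate B (K = 1.50, k = 35.0 min⁻¹)
    catalyst intermediate B → free catalyst + target (k = 890 min⁻¹)
    target → over-reaction product (k = 0.0110 min⁻¹)

At that time 20.8% is already over-reaction product. At 4.00 h the flask holds 8.87%, against 9.82% from the birth-time line. For the neighbour charged with 1.2 M we reckon a birth time of 0.471 h, which is 0.174 h later, so the line puts its tail higher by a factor of 1.12. At 8.00 h that neighbour holds 0.721%, more than the flask's 0.633%.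

The earlier runs and the new flask were computed for substances that don't exist; the scatter is artificial.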